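## Structural features

The target is an isoflavone: a 4H-chromen-4-one (benzo ring A fused to γ-pyrone ring C through C4a–C8a) carrying a 2,4-dihydroxyphenyl group (ring B) on C3 through the C3–C1' bond. Ring A is fully substituted: C5–OH, C6–prenyl, C7–OH and C8–prenyl lie between the two fusion carbons. There is no stereocentre and no stereogenic alkene, since each prenyl group ends in a gem-dimethyl alkene, so no stereocentres stand next to each other. The fragile features are:
- the two trisubstituted alkenes ortho to free phenols, which acid closes to 2,2-dimethylchromans;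
- C2 of the γ-pyrone, which hydroxide and amines attack with ring opening;
- the electron-rich tetraphenol, which is air-sensitive under base.

The 5-OH is chelated to C4=O and is difficult to alkylate once the chromone exists. The real difficulty is not the core but placing two prenyl groups on carbon at C6 and C8 of a phloroglucinol-type ring without O-alkylation, over-alkylation, wrong regiochemistry or chroman closure. The key step exploits the fact that C6 is ortho to O5 and C8 is ortho to O7: each prenyl group is first attached to oxygen as a 1,1-dimethylallyl ether and then moved to the neighbouring carbon by a [3,3] shift, which inverts the allyl unit into a 3-methylbut-2-enyl group.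

## Logic of the disconnections

14 ⇒ 13. The bonds concerned are O2'–Si and O4'–Si: the two phenols of ring B are masked as silyl ethers. Ring B must be inert during cross-coupling and during the hot step, and a silyl ether leaves under near-neutral fluoride, away from the acid that would close the ortho-prenylphenols of ring A. The gain is an end game of one operation on a compound that already has the full carbon skeleton. The forward step needs a buffered fluoride source and a neutral work-up.

13 ⇒ 11 (through 12). The C6–CH2 and C8–CH2 bonds are cut and each five-carbon unit is reattached through its tertiary carbon to O5 and O7. A tether through oxygen replaces two intermolecular C-alkylations of an ambident ring by two intramolecular shifts of fixed stoichiometry. The gain is large: ring A of 11 carries only hydrogen at C6 and C8 and derives from a symmetrical triphenol. The forward step must meet four conditions: each group must find a free ortho carbon, the dienones must enolise rather than shift again, the strained 5-O ether must not simply lose isoprene, and the product phenols must not add to their own alkenes.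

11 ⇒ 10. No skeletal bond is cut; the two vinyl groups are traced back to ethynyl groups. The tertiary propargyl ether can be made reliably on a hindered phenol and withstands warming and zerovalent palladium, whereas the tertiary allyl ether would ionise on zerovalent palladium and start to rearrange on heating. The gain is that the labile function exists for one step only before it is used. The forward step must stop at the alkene on both arms.

10 ⇒ 6 + 9. The C3–C1' bond is cut. This is the only bond between the two aromatic halves, and cutting it gives a halochromone and an arylboron partner of similar size. The gain is convergence: ring B arrives complete and already protected. The coupling must leave two terminal alkynes, two aryl silyl ethers and the base-sensitive pyrone untouched.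

9 ⇒ 8 ⇒ 7. The C1'–B bond and then the two O–Si bonds are cut, leading back to a commercial bromodiol. The demand is a borylation that avoids an aryllithium, because an ortho-silyloxy aryllithium would suffer oxygen-to-carbon silyl migration.

6 ⇒ 4 (through 5). The O1–C2, C2–C3 and C3–I bonds are cut; C2 is a one-carbon unit supplied by the first reagent of step 2. This returns ring C to an ortho-hydroxyacetophenone and installs the coupling handle in the same operation. The demand is that iodine reacts with the enaminone and not with the alkynes or the electron-rich ring.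

4 ⇒ 1 + 2 (through 3). The two O–C(tertiary) bonds are cut. Etherification is done on the acetophenone because there one ortho hydroxyl is still free of chelation, which is no longer true for O5 of a finished chromone. The gain is two commercial starting materials. The para hydroxyl and one ortho hydroxyl must react while the chelated hydroxyl, which becomes O1, stays free.

## Other disconnections considered

Alternative 1: The cut goes through ring C at C4–C3 and O1–C2. It divides the target into the salicylaldehyde 2-hydroxy-4,6-bis(methoxymethoxy)-3,5-bis(3-methylbut-2-enyl)benzaldehyde A1 and the alkyne {[2,4-bis(methoxymethoxy)phenyl]ethynyl}trimethylsilane A2.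
- Forward key step: [Cp*RhCl2]2 with Cu(OAc)2 as oxidant would activate the aldehyde C–H bond of A1 under direction of the phenoxide and insert A2 into the acyl–rhodium bond with the silyl-bearing carbon next to the metal. C–O reductive elimination would close ring C to give 5,7,2',4'-tetrakis(methoxymethoxy)-6,8-bis(3-methylbut-2-enyl)-2-(trimethylsilyl)isoflavone A3. Protodesilylation and removal of four acetals would lead to 14.
- In its favour: ring C is closed and ring B attached in one catalytic step; no halochromone or boron reagent is needed; the prenyl groups are already on carbon, so no hot step comes late.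
- Against it here: the hard problem is only moved, because A1 still needs two prenyl groups placed on carbon of an electron-rich triphenol ring. The insertion regiochemistry of A2 rests on the silyl group alone. The divalent copper oxidant and cationic trivalent rhodium meet two electron-rich alkenes. Four acetals must leave in acid, the medium that closes ortho-prenylphenols to chromans.
- Comparison: it is the equal of the chosen plan in convergence and the better in bonds formed per step (two bonds of the core at once). It is weaker in mechanistic control of prenyl placement and in the end game. With separate routes to A1 and A2 and three operations after the coupling, it offers no gain in step count.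

Alternative 2: The cut is the C5–C6 bond of ring A, which opens the benzo ring to a chain on a pyranone: methyl 5-[2,4-bis(methoxymethoxy)phenyl]-2-(2,10-dimethyl-6-oxoundeca-2,9-dien-5-yl)-4-oxo-4H-pyran-3-carboxylate A4.
- Forward key step: two equivalents of LiN(iPr)2 would form the dianion of A4, first at the doubly activated C8 position and then at C6. The C6 enolate would attack the ester carbon in a 6-exo-trig Dieckmann-type acylation. Loss of methoxide and enolisation would aromatise ring A to 5,7-dihydroxy-2',4'-bis(methoxymethoxy)-6,8-bis(3-methylbut-2-enyl)isoflavone A5.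
- In its favour: both prenyl groups are fixed by carbons of the chain, so their positions are beyond doubt. On this point it is better than the chosen plan, whose outcome depends on the course of two shifts. Ring A also appears at the phenol oxidation level without an oxidant, and the chelated 5-OH needs no protection.
- Against it here: A4 is a trisubstituted pyranone with a branched, doubly prenylated ketone chain and would take many steps. A strong amide base meets a pyranone that accepts nucleophiles at its oxygen-bearing carbons and opens readily. The site of the second deprotonation and competing attack on the pyranone carbonyl are uncertain. The ring B acetals again need acid at the end.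
- Comparison: it is roughly equal after the key step (one deprotection in each plan). It is far longer before it, because the chosen plan buys ring A as 1.

Alternative 3: The cut removes four bonds of ring B (C1'–C2', C2'–C3', C4'–C5', C5'–C6'). It leaves the diazoketone (E)-1-diazo-4-[5,7-bis(methoxymethoxy)-6,8-bis(3-methylbut-2-enyl)-4-oxo-4H-chromen-3-yl]but-3-en-2-one A6 and (triisopropylsiloxy)acetylene A7.
- Forward key step: irradiation of A6 would set off a cascade of Wolff rearrangement, [2+2] union with A7, four-electron ring opening and six-electron ring closure. Enolisation would deliver 2'-hydroxy-5,7-bis(methoxymethoxy)-6,8-bis(3-methylbut-2-enyl)-4'-(triisopropylsiloxy)isoflavone A8.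
- In its favour: the 1,3-dioxygen pattern of ring B is guaranteed by the cycloaddition, and O2' and O4' emerge differentiated. That is better than the chosen plan, which gives two identical silyl ethers, though it is immaterial for 14. No transition metal is needed.
- Against it here: it builds a ring that is bought complete as 7. Ring A with both prenyl groups must exist beforehand, so the central problem is untouched. The chromone itself absorbs light, and the carbene and ketene stages pass two nucleophilic alkenes. A6 needs several functional-group operations on a prenylated chromone. Acid is again needed for the acetals.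
- Comparison: it is mechanistically elegant but spends its key step on the wrong ring, and it is much longer than the chosen plan.

Key step: step 7

Remark: isoflavone numbering is used throughout (O1, C2 to C8a, ring B primed); 1 is used anhydrous (the commercial monohydrate is dried first), because water would hydrolyse 3.

## Route

Step 1
Reactants: 1 2,4,6-trihydroxyacetophenone; 2 2-methylbut-3-yn-2-ol
Product: 4 1-[2-hydroxy-4,6-bis(2-methylbut-3-yn-2-yloxy)phenyl]ethanone, via 2-methylbut-3-yn-2-yl trifluoroacetate 3 (not isolated)
Conditions: 2 (2.4 equiv), (CF3CO)2O, DBU, MeCN, −5 °C; then 1, DBU, CuCl2·2H2O (cat.), MeCN, −5 to 0 °C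
Reagents that add atoms: none
Why: Copper-catalysed propargylic etherification of phenoxides with a tertiary propargyl trifluoroacetate (copper acetylide/allenylidene pathway). The para hydroxyl and one ortho hydroxyl should react; the last hydroxyl stays hydrogen-bonded to the acetyl carbonyl, is the least nucleophilic and is kept free to become O1.

Step 2
Reactants: 4 1-[2-hydroxy-4,6-bis(2-methylbut-3-yn-2-yloxy)phenyl]ethanone
Product: 6 3-iodo-5,7-bis(2-methylbut-3-yn-2-yloxy)-4H-chromen-4-one, via dimethylamino enone 5 (not isolated)
Conditions: Me2NCH(OMe)2, toluene, 80 °C; evaporate; then I2, pyridine, CHCl3, 0 °C to rt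
Reagents that add atoms: N,N-dimethylformamide dimethyl acetal, COC(OC)N(C)C; iodine, II
Why: Condensation of the acetyl methyl with the amide acetal gives enaminone 5; iodine attacks its α-carbon, the phenol adds to the iminium carbon and dimethylamine is lost (iodocyclisation of 2-hydroxyaryl enaminones to 3-iodochromones). At 80 °C the propargyl ethers are below their rearrangement threshold, and the enaminone should outcompete alkynes and arene for one equivalent of iodine.

Step 3
Reactants: 7 4-bromoresorcinol
Product: 8 1-bromo-2,4-bis(tert-butyldimethylsilyloxy)benzene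
Conditions: TBSCl, imidazole, DMF, rt
Reagents that add atoms: tert-butyldimethylsilyl chloride, CC(C)(C)[Si](C)(C)Cl
Why: Standard O-silylation of phenols with a silyl chloride and imidazole; both hydroxyls react.

Step 4
Reactants: 8 1-bromo-2,4-bis(tert-butyldimethylsilyloxy)benzene
Product: 9 2-[2,4-bis(tert-butyldimethylsilyloxy)phenyl]-4,4,5,5-tetramethyl-1,3,2-dioxaborolane
Conditions: B2pin2, Pd(dppf)Cl2 (cat.), KOAc, 1,4-dioxane, 85 °C
Reagents that add atoms: bis(pinacolato)diboron, CC1(C)OB(OC1(C)C)B1OC(C)(C)C(C)(C)O1
Why: Miyaura borylation (zerovalent palladium, acetate-assisted transmetalation from the diboron). It is preferred to bromine–lithium exchange because an ortho-lithiated aryl silyl ether would undergo a 1,3 oxygen-to-carbon silyl shift (retro-Brook rearrangement).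

Step 5
Reactants: 6 3-iodo-5,7-bis(2-methylbut-3-yn-2-yloxy)-4H-chromen-4-one; 9 2-[2,4-bis(tert-butyldimethylsilyloxy)phenyl]-4,4,5,5-tetramethyl-1,3,2-dioxaborolane
Product: 10 2',4'-bis(tert-butyldimethylsilyloxy)-5,7-bis(2-methylbut-3-yn-2-yloxy)isoflavone
Conditions: Pd(dppf)Cl2 (cat.), Na2CO3, DME–H2O, 60 °C, degassed, no copper, no amine
Reagents that add atoms: none
Why: Suzuki–Miyaura coupling of a 3-iodochromone with an arylboronic ester. Oxidative addition to the C3–I bond is fast, and without copper or amine the terminal alkynes should remain spectators; carbonate at 60 °C is too mild to open the pyrone or strip the aryl silyl ethers.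

Step 6
Reactants: 10 2',4'-bis(tert-butyldimethylsilyloxy)-5,7-bis(2-methylbut-3-yn-2-yloxy)isoflavone
Product: 11 2',4'-bis(tert-butyldimethylsilyloxy)-5,7-bis(2-methylbut-3-en-2-yloxy)isoflavone
Conditions: H2 (1 atm), Pd/CaCO3 poisoned with Pb(OAc)2, quinoline, EtOAc, rt; stopped after 2 equiv H2; work-up without acid, below 30 °C
Reagents that add atoms: none
Why: Semihydrogenation of terminal alkynes over lead-poisoned palladium with quinoline (Lindlar reduction); the chromone C2=C3 bond, the arenes and the silyl ethers are untouched. Cold, acid-free handling keeps 11 from rearranging early or losing its peri ether.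

Step 7
Reactants: 11 2',4'-bis(tert-butyldimethylsilyloxy)-5,7-bis(2-methylbut-3-en-2-yloxy)isoflavone
Product: 13 2',4'-bis(tert-butyldimethylsilyloxy)-5,7-dihydroxy-6,8-bis(3-methylbut-2-enyl)isoflavone, via mono-shifted 5-hydroxy-6-prenyl 7-ether 12 (not isolated)
Conditions: PhNEt2 (degassed), 170 °C, Ar; then chromatography
Reagents that add atoms: none
Why: Each tertiary allyl aryl ether should undergo a concerted, suprafacial [3,3]-sigmatropic shift through a chair-like transition state (aromatic Claisen rearrangement; the closest known cases are 1,1-dimethylallyl ethers at O7 of coumarins, chromones and xanthones), in which allyl inversion turns O–CMe2–CH=CH2 into C–CH2–CH=CMe2 and the ortho-dienone then enolises to the phenol. The 5-O ether is twisted out of the ring plane by the peri C4 carbonyl, gains a hydrogen bond to that carbonyl on migration and has C6 as its only free ortho carbon, so it is expected to move first and give 12. In 12 the 7-O ether has C8 as its only free ortho carbon, and the second shift gives 13. The selectivity needed is that the 7-O group never reaches C6 ahead of the 5-O group; besides the rate advantage of the strained 5-O ether, C6 is shielded by two tert-alkoxy groups and the 7-O group of a chromone is expected to prefer C8 in any case, so both possible orders converge on 13. The basic amine solvent speeds enolisation of the dienones, which should outrun a Cope shift towards C8, and keeps the medium free of acid so that the ortho-prenylphenols do not close to chromans. No ring is closed and no stereocentre is formed. The aryl silyl ethers are thermally inert, and any silyl transfer to O7 would be erased in step 8.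

Step 8
Reactants: 13 2',4'-bis(tert-butyldimethylsilyloxy)-5,7-dihydroxy-6,8-bis(3-methylbut-2-enyl)isoflavone
Product: 14 5,7,2',4'-tetrahydroxy-6,8-bis(3-methylbut-2-enyl)isoflavone
Conditions: TBAF, AcOH, THF, 0 °C to rt; pH 7 buffer work-up
Reagents that add atoms: none
Why: Fluoride-induced cleavage of aryl silyl ethers, driven by Si–F bond formation. Acetic acid buffers the phenoxides so the tetraphenol is not held under base, and no acid strong enough to cyclise the ortho-prenylphenols is present.

## Compound list

1 | 2,4,6-trihydroxyacetophenone | CC(=O)c1c(O)cc(O)cc1O | starting material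
2 | 2-methylbut-3-yn-2-ol | CC(C)(O)C#C | starting material
3 | 2-methylbut-3-yn-2-yl trifluoroacetate | C#CC(C)(C)OC(=O)C(F)(F)F | intermediate (not isolated)
4 | 1-[2-hydroxy-4,6-bis(2-methylbut-3-yn-2-yloxy)phenyl]ethanone | CC(=O)c1c(O)cc(OC(C)(C)C#C)cc1OC(C)(C)C#C | intermediate
5 | (E)-3-(dimethylamino)-1-[2-hydroxy-4,6-bis(2-methylbut-3-yn-2-yloxy)phenyl]prop-2-en-1-one | CN(C)/C=C/C(=O)c1c(O)cc(OC(C)(C)C#C)cc1OC(C)(C)C#C | intermediate (not isolated)
6 | 3-iodo-5,7-bis(2-methylbut-3-yn-2-yloxy)-4H-chromen-4-one | C#CC(C)(C)Oc1cc(OC(C)(C)C#C)c2c(=O)c(I)coc2c1 | intermediate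
7 | 4-bromoresorcinol (4-bromobenzene-1,3-diol) | Oc1ccc(Br)c(O)c1 | starting material
8 | 1-bromo-2,4-bis(tert-butyldimethylsilyloxy)benzene | CC(C)(C)[Si](C)(C)Oc1ccc(Br)c(O[Si](C)(C)C(C)(C)C)c1 | intermediate
9 | 2-[2,4-bis(tert-butyldimethylsilyloxy)phenyl]-4,4,5,5-tetramethyl-1,3,2-dioxaborolane | CC(C)(C)[Si](C)(C)Oc1ccc(B2OC(C)(C)C(C)(C)O2)c(O[Si](C)(C)C(C)(C)C)c1 | intermediate
10 | 2',4'-bis(tert-butyldimethylsilyloxy)-5,7-bis(2-methylbut-3-yn-2-yloxy)isoflavone | C#CC(C)(C)Oc1cc(OC(C)(C)C#C)c2c(=O)c(-c3ccc(O[Si](C)(C)C(C)(C)C)cc3O[Si](C)(C)C(C)(C)C)coc2c1 | intermediate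
11 | 2',4'-bis(tert-butyldimethylsilyloxy)-5,7-bis(2-methylbut-3-en-2-yloxy)isoflavone | C=CC(C)(C)Oc1cc(OC(C)(C)C=C)c2c(=O)c(-c3ccc(O[Si](C)(C)C(C)(C)C)cc3O[Si](C)(C)C(C)(C)C)coc2c1 | intermediate
12 | 2',4'-bis(tert-butyldimethylsilyloxy)-5-hydroxy-7-(2-methylbut-3-en-2-yloxy)-6-(3-methylbut-2-enyl)isoflavone | C=CC(C)(C)Oc1cc2occ(-c3ccc(O[Si](C)(C)C(C)(C)C)cc3O[Si](C)(C)C(C)(C)C)c(=O)c2c(O)c1CC=C(C)C | intermediate (not isolated)
13 | 2',4'-bis(tert-butyldimethylsilyloxy)-5,7-dihydroxy-6,8-bis(3-methylbut-2-enyl)isoflavone | CC(C)=CCc1c(O)c(CC=C(C)C)c2occ(-c3ccc(O[Si](C)(C)C(C)(C)C)cc3O[Si](C)(C)C(C)(C)C)c(=O)c2c1O | intermediate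
14 | 5,7,2',4'-tetrahydroxy-6,8-bis(3-methylbut-2-enyl)isoflavone | CC(C)=CCc1c(O)c(CC=C(C)C)c2occ(-c3ccc(O)cc3O)c(=O)c2c1O | target

Total step count: 8. Longest linear sequence: 6 steps (steps 1, 2, 5, 6, 7, 8); steps 3 and 4 form the side branch to 9.

## Least certain steps

Step 7 (key step). The most likely failure is fragmentation of the strained tertiary 5-O ether with loss of isoprene before it can shift. A second is a Cope shift of the first ortho-dienone towards C8 before it enolises. A third is arrival of the 7-O group at C6 ahead of the 5-O group. Each would give missing or misplaced prenyl groups.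

The fallback moves plain allyl groups, for which inversion makes no difference, and adds the methyl groups afterwards. It sets out from 1:
- Double O-allylation (allyl bromide, K2CO3, acetone) should give 1-[2-hydroxy-4,6-bis(prop-2-enyloxy)phenyl]ethanone F1.
- The sequence of step 2, passing through the enaminone (E)-3-(dimethylamino)-1-[2-hydroxy-4,6-bis(prop-2-enyloxy)phenyl]prop-2-en-1-one F2, should give 3-iodo-5,7-bis(prop-2-enyloxy)-4H-chromen-4-one F3.
- Coupling with 9 as in step 5 should give 2',4'-bis(tert-butyldimethylsilyloxy)-5,7-bis(prop-2-enyloxy)isoflavone F4.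
- Primary allyl aryl ethers cannot lose a diene, and an allyl group is unchanged by inversion. Every Claisen or Claisen–Cope path in PhNEt2 at 200 °C should therefore end in 6,8-diallyl-2',4'-bis(tert-butyldimethylsilyloxy)-5,7-dihydroxyisoflavone F5.
- Olefin cross-metathesis of F5 with 2-methylbut-2-ene (second-generation Grubbs catalyst, RuCl2(=CHPh)(H2IMes)(PCy3)) should convert both allyl groups into prenyl groups and come back to the route at 13.

Step 1. The most likely failure is incomplete etherification of the hindered ortho hydroxyl, stopping at the 4-mono ether. C-alkylation of the phloroglucinol ring is the other risk.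

The fallback installs the ether directly at the alkene oxidation level by palladium-catalysed decarboxylative O-allylation. It sets out from 1:
- tert-Butyl 2-methylbut-3-en-2-yl carbonate F6 is made from 2-methylbut-3-en-2-ol and Boc2O.
- With Pd(PPh3)4 in THF at 0 °C the phenoxide attacks the more substituted terminus of the π-allyl complex of divalent palladium under kinetic control. This should convert 1 into 1-[2-hydroxy-4,6-bis(2-methylbut-3-en-2-yloxy)phenyl]ethanone F7.
- The sequence of step 2, through the enaminone (E)-3-(dimethylamino)-1-[2-hydroxy-4,6-bis(2-methylbut-3-en-2-yloxy)phenyl]prop-2-en-1-one F8, should give 3-iodo-5,7-bis(2-methylbut-3-en-2-yloxy)-4H-chromen-4-one F9.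
- Coupling of F9 with 9, using a fast catalyst at 40 °C or below to outrun ionisation of the allyl ethers by zerovalent palladium, comes back to the route at 11. Steps 5 and 6 are then not needed.

Step 5. The most likely failure is reaction of the terminal alkynes with the arylpalladium iodide (alkynylation, oligomers) under the basic aqueous conditions. Protodeboronation of the electron-rich boronate and partial loss of silyl groups are further risks.

The fallback is a base-free Negishi coupling. It sets out from 8: magnesium insertion in the presence of LiCl and ZnCl2 (THF, rt) should give [2,4-bis(tert-butyldimethylsilyloxy)phenyl]zinc chloride F10. With 6 and Pd(PPh3)4 in THF at rt this should come back to the route at 10. Without base the alkyne C–H bond is not activated, and no water reaches the silyl ethers.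

Step 6. The most likely failure is over-reduction of one or both terminal alkynes to ethyl groups. The resulting tert-pentyl ethers cannot rearrange and would be hard to separate. Incomplete reduction is the other risk.

The fallback is stoichiometric hydroboration–protonolysis. It sets out from 10: dicyclohexylborane (THF, 0 °C) should add once to each terminal alkyne to give 2',4'-bis(tert-butyldimethylsilyloxy)-5,7-bis{[(E)-4-(dicyclohexylboryl)-2-methylbut-3-en-2-yl]oxy}isoflavone F11. Protonolysis of the two C–B bonds with acetic acid should come back to the route at 11. An alkenylborane cannot be reduced further, so the over-reduction path is absent.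

## Further compounds

F1 | step 7 | 1-[2-hydroxy-4,6-bis(prop-2-enyloxy)phenyl]ethanone | CC(=O)c1c(O)cc(OCC=C)cc1OCC=C
F2 | step 7 | (E)-3-(dimethylamino)-1-[2-hydroxy-4,6-bis(prop-2-enyloxy)phenyl]prop-2-en-1-one | CN(C)/C=C/C(=O)c1c(O)cc(OCC=C)cc1OCC=C
F3 | step 7 | 3-iodo-5,7-bis(prop-2-enyloxy)-4H-chromen-4-one | C=CCOc1cc(OCC=C)c2c(=O)c(I)coc2c1
F4 | step 7 | 2',4'-bis(tert-butyldimethylsilyloxy)-5,7-bis(prop-2-enyloxy)isoflavone | C=CCOc1cc(OCC=C)c2c(=O)c(-c3ccc(O[Si](C)(C)C(C)(C)C)cc3O[Si](C)(C)C(C)(C)C)coc2c1
F5 | step 7 | 6,8-diallyl-2',4'-bis(tert-butyldimethylsilyloxy)-5,7-dihydroxyisoflavone | C=CCc1c(O)c(CC=C)c2occ(-c3ccc(O[Si](C)(C)C(C)(C)C)cc3O[Si](C)(C)C(C)(C)C)c(=O)c2c1O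
F6 | step 1 | tert-butyl 2-methylbut-3-en-2-yl carbonate | C=CC(C)(C)OC(=O)OC(C)(C)C
F7 | step 1 | 1-[2-hydroxy-4,6-bis(2-methylbut-3-en-2-yloxy)phenyl]ethanone | CC(=O)c1c(O)cc(OC(C)(C)C=C)cc1OC(C)(C)C=C
F8 | step 1 | (E)-3-(dimethylamino)-1-[2-hydroxy-4,6-bis(2-methylbut-3-en-2-yloxy)phenyl]prop-2-en-1-one | CN(C)/C=C/C(=O)c1c(O)cc(OC(C)(C)C=C)cc1OC(C)(C)C=C
F9 | step 1 | 3-iodo-5,7-bis(2-methylbut-3-en-2-yloxy)-4H-chromen-4-one | C=CC(C)(C)Oc1cc(OC(C)(C)C=C)c2c(=O)c(I)coc2c1
F10 | step 5 | [2,4-bis(tert-butyldimethylsilyloxy)phenyl]zinc chloride | CC(C)(C)[Si](C)(C)Oc1ccc([Zn]Cl)c(O[Si](C)(C)C(C)(C)C)c1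
F11 | step 6 | 2',4'-bis(tert-butyldimethylsilyloxy)-5,7-bis{[(E)-4-(dicyclohexylboryl)-2-methylbut-3-en-2-yl]oxy}isoflavone | C1CCCCC1B(C1CCCCC1)/C=C/C(C)(C)Oc1cc(OC(C)(C)/C=C/B(C2CCCCC2)C2CCCCC2)c2c(=O)c(-c3ccc(O[Si](C)(C)C(C)(C)C)cc3O[Si](C)(C)C(C)(C)C)coc2c1
A1 | alternative 1 | 2-hydroxy-4,6-bis(methoxymethoxy)-3,5-bis(3-methylbut-2-enyl)benzaldehyde | O=Cc1c(O)c(CC=C(C)C)c(OCOC)c(CC=C(C)C)c1OCOC
A2 | alternative 1 | {[2,4-bis(methoxymethoxy)phenyl]ethynyl}trimethylsilane | C[Si](C)(C)C#Cc1ccc(OCOC)cc1OCOC
A3 | alternative 1 | 5,7,2',4'-tetrakis(methoxymethoxy)-6,8-bis(3-methylbut-2-enyl)-2-(trimethylsilyl)isoflavone | CC(C)=CCc1c(OCOC)c(CC=C(C)C)c2oc([Si](C)(C)C)c(-c3ccc(OCOC)cc3OCOC)c(=O)c2c1OCOC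
A4 | alternative 2 | methyl 5-[2,4-bis(methoxymethoxy)phenyl]-2-(2,10-dimethyl-6-oxoundeca-2,9-dien-5-yl)-4-oxo-4H-pyran-3-carboxylate | COC(=O)c1c(C(CC=C(C)C)C(=O)CCC=C(C)C)occ(-c2ccc(OCOC)cc2OCOC)c1=O
A5 | alternative 2 | 5,7-dihydroxy-2',4'-bis(methoxymethoxy)-6,8-bis(3-methylbut-2-enyl)isoflavone | CC(C)=CCc1c(O)c(CC=C(C)C)c2occ(-c3ccc(OCOC)cc3OCOC)c(=O)c2c1O
A6 | alternative 3 | (E)-1-diazo-4-[5,7-bis(methoxymethoxy)-6,8-bis(3-methylbut-2-enyl)-4-oxo-4H-chromen-3-yl]but-3-en-2-one | [N-]=[N+]=CC(=O)/C=C/c1coc2c(CC=C(C)C)c(OCOC)c(CC=C(C)C)c(OCOC)c2c1=O
A7 | alternative 3 | (triisopropylsiloxy)acetylene | C#CO[Si](C(C)C)(C(C)C)C(C)C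
A8 | alternative 3 | 2'-hydroxy-5,7-bis(methoxymethoxy)-6,8-bis(3-methylbut-2-enyl)-4'-(triisopropylsiloxy)isoflavone | CC(C)=CCc1c(OCOC)c(CC=C(C)C)c2occ(-c3ccc(O[Si](C(C)C)(C(C)C)C(C)C)cc3O)c(=O)c2c1OCOC
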